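**Retrosynthetic overview**
- **Feature:** ring A of the chroman (C4a, C5, C6, C7, C8, C8a) is a fully differentiated phloroglucinol. It has oxygen on C5, C7 and C8a (O1), carbon on C4a (C4) and C6 (the acyl chain), and hydrogen only on C8. A pyran-fused vinylketene (C7, C4a, C8a, C8) and a siloxyalkyne (C5, C6) deliver exactly this sequence.
- **Endgame:** the target comes from MOM removal, the aryl ketone from the benzylic carbinol, and the carbinol from the silyl-protected benzannulation product, with the C7 phenol capped first.
- **Key disconnection:** ring A comes from the pyran-fused cyclobutenone and the ring B siloxyalkyne. C6–C7 and C4a–C5 are new bonds and C7–C8 is re-formed.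
- **Fragments:** the cyclobutenone comes from acid closure of the pyran ring on 2-prenylcyclobutane-1,3-dione, itself from ketene and prenylated ethoxyacetylene. The siloxyalkyne comes from acetylide oxidation and silylation, preceded by ring B propanal plus ethynylmagnesium bromide, starting from 5-bromovanillin (methyl moved from O3 to O4, Stille prenylation).
- **Ring order:** ring B is bought, then the four-membered ring is made, then the pyran ring, and benzene ring A last.

Key step: step 15

Assumption: the target has no stereocentre. The carbinol carbon made in step 12 is carried as a racemate and erased in step 18.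
Abbreviation: Ar = 4-methoxy-3-(methoxymethoxy)-5-(3-methylbut-2-en-1-yl)phenyl.

**Step 1**
Reactants: 1 ethoxyacetylene; 2 prenyl bromide (1-bromo-3-methylbut-2-ene)
Product: 4 1-ethoxy-5-methylhex-4-en-1-yne, via lithium ethoxyacetylide 3 (not isolated)
Conditions: n-BuLi, THF, −78 °C; then 2, DMPU, −78 °C to rt
Reagents that add atoms: none
Why: SN2 alkylation of a lithium alkoxyacetylide by a primary allylic bromide is standard acetylide alkylation, and attack at the unhindered CH2 terminus rather than the fully substituted γ-carbon keeps the prenyl group linear.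

**Step 2**
Reactants: 4 1-ethoxy-5-methylhex-4-en-1-yne; 5 acetone
Product: 7 3-ethoxy-2-(3-methylbut-2-en-1-yl)cyclobut-2-en-1-one, via ketene 6 (not isolated)
Conditions: 5 cracked in a hot-wire ketene generator (ca. 700 °C), gas stream passed into 4, CH2Cl2, 0 °C to rt
Reagents that add atoms: none
Why: The thermal [2+2] cycloaddition of ketene with 1-alkoxyalkynes is a known route to 3-alkoxycyclobutenones; the nucleophilic prenyl-bearing alkyne carbon bonds to the ketene carbonyl carbon, which puts prenyl on C2 and ethoxy on C3, and the unactivated prenyl alkene does not add ketene.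

**Step 3**
Reactants: 7 3-ethoxy-2-(3-methylbut-2-en-1-yl)cyclobut-2-en-1-one
Product: 8 3-hydroxy-2-(3-methylbut-2-en-1-yl)cyclobut-2-en-1-one (enol form of 2-prenylcyclobutane-1,3-dione)
Conditions: 1 M aq HCl, THF, 0 °C to rt
Reagents that add atoms: water, O
Why: Acid hydrolysis of the vinylogous ester (addition of water at C3, loss of ethanol) is the known way from 3-ethoxycyclobutenones to cyclobutane-1,3-diones, which rest as the acidic enol, and cold dilute acid is too weak to hydrate the prenyl alkene.

**Step 4**
Reactants: 8 3-hydroxy-2-(3-methylbut-2-en-1-yl)cyclobut-2-en-1-one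
Product: 9 3,3-dimethyl-2-oxabicyclo[4.2.0]oct-1(6)-en-7-one
Conditions: TfOH (5 mol %), CH2Cl2, 0 °C to rt
Reagents that add atoms: none
Why: Markovnikov acid-catalysed intramolecular hydroalkoxylation, the reaction that closes 2-prenyl cyclic 1,3-diones and ortho-prenylphenols to 2,2-dimethylpyrans, traps the tertiary cation with the enol oxygen in a six-membered ring, and because the two enol forms of 8 are identical only one product can form.

**Step 5**
Reactants: 10 5-bromovanillin (3-bromo-4-hydroxy-5-methoxybenzaldehyde)
Product: 11 3-bromo-4,5-dihydroxybenzaldehyde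
Conditions: AlCl3, pyridine, CH2Cl2, reflux; then aq HCl
Reagents that add atoms: none
Why: AlCl3–pyridine cleaves an aryl methyl ether next to a free phenol through a five-membered aluminium chelate (Lewis acid ether cleavage), a known reaction of 5-halovanillins that leaves aldehyde and bromide alone.

**Step 6**
Reactants: 11 3-bromo-4,5-dihydroxybenzaldehyde
Product: 12 3-bromo-5-hydroxy-4-methoxybenzaldehyde
Conditions: MeI, Li2CO3, DMF, 40 °C
Reagents that add atoms: iodomethane, CI
Why: Williamson methylation under weak-base control: the hydroxyl para to the formyl group and ortho to bromine is the more acidic one, so Li2CO3 ionises and MeI alkylates only this oxygen, the known regiochemistry of 3,4-dihydroxybenzaldehydes.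

**Step 7**
Reactants: 12 3-bromo-5-hydroxy-4-methoxybenzaldehyde
Product: 13 3-bromo-4-methoxy-5-(methoxymethoxy)benzaldehyde
Conditions: MOMCl, i-Pr2NEt, CH2Cl2, 0 °C to rt
Reagents that add atoms: chloromethyl methyl ether, COCCl
Why: Standard MOM ether formation on the remaining phenol; the acetal survives the bases, organometallics and heat to come and falls in the last step.

**Step 8**
Reactants: 13 3-bromo-4-methoxy-5-(methoxymethoxy)benzaldehyde
Product: 14 methyl (E)-3-[3-bromo-4-methoxy-5-(methoxymethoxy)phenyl]prop-2-enoate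
Conditions: Ph3P=CHCO2Me, PhMe, 80 °C
Reagents that add atoms: methyl (triphenylphosphoranylidene)acetate, COC(=O)C=P(c1ccccc1)(c1ccccc1)c1ccccc1
Why: Wittig olefination with a stabilised ylide gives the E-cinnamate, and removing the aldehyde before the tin reagent arrives avoids palladium-catalysed allylation of the carbonyl group.

**Step 9**
Reactants: 14 methyl (E)-3-[3-bromo-4-methoxy-5-(methoxymethoxy)phenyl]prop-2-enoate
Product: 15 methyl (E)-3-Ar-prop-2-enoate
Conditions: Bu3SnCH2CH=CMe2, Pd(PPh3)4 (5 mol %), DMF, 90 °C
Reagents that add atoms: tributyl(3-methylbut-2-en-1-yl)stannane, CCCC[Sn](CCCC)(CCCC)CC=C(C)C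
Why: Stille coupling of an aryl bromide with a prenylstannane; reductive elimination takes place from the less hindered σ-prenyl palladium species so that the linear prenyl arene is expected, and ester, MOM ether and enoate are tolerated.

**Step 10**
Reactants: 15 methyl (E)-3-Ar-prop-2-enoate
Product: 16 methyl 3-Ar-propanoate
Conditions: Mg turnings, MeOH, 0 °C to rt
Reagents that add atoms: none
Why: Dissolving-metal conjugate reduction with magnesium in methanol reduces only the aryl-conjugated enoate by electron transfer, so the isolated prenyl alkene that catalytic hydrogenation would endanger is untouched, and a methyl ester cannot scramble in methanol.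

**Step 11**
Reactants: 16 methyl 3-Ar-propanoate
Product: 17 3-Ar-propanal
Conditions: i-Bu2AlH (1.1 equiv), CH2Cl2, −78 °C; MeOH, then aq potassium sodium tartrate
Reagents that add atoms: none
Why: Partial ester reduction with one equivalent of i-Bu2AlH at low temperature stops at the tetrahedral aluminium hemiacetal, which releases the aldehyde only on work-up.

**Step 12**
Reactants: 17 3-Ar-propanal; 18 ethynylmagnesium bromide
Product: 19 racemic 5-Ar-pent-1-yn-3-ol
Conditions: THF, 0 °C; then aq NH4Cl
Reagents that add atoms: none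
Why: Grignard 1,2-addition of an acetylide to an aldehyde; the new carbinol centre forms without control as a racemate, which is harmless because it becomes the ketone carbon in step 18.

**Step 13**
Reactants: 19 racemic 5-Ar-pent-1-yn-3-ol
Product: 20 racemic 3-(tert-butyldimethylsilyloxy)-5-Ar-pent-1-yne
Conditions: TBSCl, imidazole, DMF, rt
Reagents that add atoms: tert-butyldimethylsilyl chloride, CC(C)(C)[Si](C)(C)Cl
Why: Standard silylation masks the propargylic alcohol so that only the alkyne C–H is acidic in the next step.

**Step 14**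
Reactants: 20 racemic 3-(tert-butyldimethylsilyloxy)-5-Ar-pent-1-yne
Product: 23 racemic 3-(tert-butyldimethylsilyloxy)-5-Ar-1-(triisopropylsilyloxy)pent-1-yne, via lithium acetylide 21 (not isolated), via lithium ynolate 22 (not isolated)
Conditions: n-BuLi, THF, −78 °C; t-BuOOLi [t-BuOOH + LiN(SiMe3)2, THF, −78 °C], to 0 °C; i-Pr3SiOTf, −78 to 0 °C
Reagents that add atoms: tert-butyl hydroperoxide, CC(C)(C)OO; triisopropylsilyl trifluoromethanesulfonate, CC(C)[Si](C(C)C)(C(C)C)OS(=O)(=O)C(F)(F)F
Why: Known siloxyalkyne synthesis by acetylide oxidation: the lithium acetylide attacks the peroxide oxygen of t-BuOOLi to give the ynolate, which the bulky silyl triflate traps on oxygen, and loss of silanolate from 22 would have to give a high-energy alkylideneketene, so the propargylic silyl ether should hold.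

**Step 15**
Reactants: 9 3,3-dimethyl-2-oxabicyclo[4.2.0]oct-1(6)-en-7-one; 23 racemic 3-(tert-butyldimethylsilyloxy)-5-Ar-1-(triisopropylsilyloxy)pent-1-yne
Product: 28 racemic 6-[1-(tert-butyldimethylsilyloxy)-3-Ar-propyl]-2,2-dimethyl-5-(triisopropylsilyloxy)chroman-7-ol, via pyran vinylketene 24 (not isolated), via spiro cyclobutenone 25 (not isolated), via dienylketene 26 (not isolated), via cyclohexadienone 27 (not isolated)
Conditions: 9 (1.2 equiv), PhMe (0.5 M), argon, base-washed sealed tube, 110 °C then 135 °C
Reagents that add atoms: none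
Why: Proposed new method: thermal 4π electrocyclic opening of 9 gives vinylketene 24, whose ketene and enol-ether methylene are both exocyclic to the pyran ring and so locked s-cis, and the chain-bearing nucleophilic carbon of 23 attacks the ketene carbonyl carbon (C6–C7) while the silyloxy carbon closes onto the ketene α-carbon (C4a–C5) in a [2+2] cycloaddition to spiro cyclobutenone 25. Reversible 4π opening of 25 gives dienylketene 26, ring A is closed by 6π disrotatory electrocyclisation between ketene carbon C7 and methylene C8, and dienone 27 tautomerises to phenol 28. The closest known reaction type is the Danheiser benzannulation of 3-alkyl- and 2,3-dialkylcyclobutenones with triisopropylsiloxyalkynes; what has not been shown is a ring-fused 3-alkoxy-2-alkylcyclobutenone, whose vinylogous-ester stabilisation should only raise the temperature of the first opening. No stereocentre is created, since the spiro centre of 25 is lost in 26 and the racemic carbinol carbon is a spectator. The step needs a regioselective [2+2] addition, secured by the oxygen-polarised alkyne whose β-carbon is its only nucleophilic site, and chemoselectivity over the prenyl alkene, secured because unactivated trisubstituted alkenes do not add vinylketenes at these temperatures. Only the isomer of 26 with the ketene cis to C8a can close, and the reversible opening of 25 funnels the other isomer back.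

**Step 16**
Reactants: 28 racemic 6-[1-(tert-butyldimethylsilyloxy)-3-Ar-propyl]-2,2-dimethyl-5-(triisopropylsilyloxy)chroman-7-ol
Product: 29 racemic 6-[1-(tert-butyldimethylsilyloxy)-3-Ar-propyl]-7-(methoxymethoxy)-2,2-dimethyl-5-(triisopropylsilyloxy)chroman
Conditions: MOMCl, i-Pr2NEt, Bu4NI (cat.), CH2Cl2, 0 °C to rt
Reagents that add atoms: chloromethyl methyl ether, COCCl
Why: Standard MOM ether formation on the only free phenol; capping C7–OH halves the ortho-quinone methide pathways of the later carbinol, leaves a single phenol in the oxidation, and costs no extra deprotection because it falls with the ring B MOM group.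

**Step 17**
Reactants: 29 racemic 6-[1-(tert-butyldimethylsilyloxy)-3-Ar-propyl]-7-(methoxymethoxy)-2,2-dimethyl-5-(triisopropylsilyloxy)chroman
Product: 30 racemic 6-(1-hydroxy-3-Ar-propyl)-7-(methoxymethoxy)-2,2-dimethylchroman-5-ol
Conditions: Bu4NF, AcOH (1:1, 3 equiv), THF, 0 °C to rt
Reagents that add atoms: none
Why: Fluoride desilylation cleaves the aryl TIPS and the alkyl TBS ether, and acetic acid buffering keeps the liberated C5 phenol protonated so that it does not expel the benzylic oxygen as an ortho-quinone methide.

**Step 18**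
Reactants: 30 racemic 6-(1-hydroxy-3-Ar-propyl)-7-(methoxymethoxy)-2,2-dimethylchroman-5-ol
Product: 31 1-[5-hydroxy-7-(methoxymethoxy)-2,2-dimethylchroman-6-yl]-3-Ar-propan-1-one
Conditions: activated MnO2 (excess), CH2Cl2, rt
Reagents that add atoms: none
Why: Activated MnO2 oxidises benzylic alcohols selectively, ortho-hydroxybenzylic ones included, the product is stabilised at once by the hydrogen bond from C5–OH to the carbonyl oxygen, and the racemic centre is erased here.

**Step 19**
Reactants: 31 1-[5-hydroxy-7-(methoxymethoxy)-2,2-dimethylchroman-6-yl]-3-Ar-propan-1-one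
Product: 32 1-(5,7-dihydroxy-2,2-dimethylchroman-6-yl)-3-[3-hydroxy-4-methoxy-5-(3-methylbut-2-en-1-yl)phenyl]propan-1-one (target)
Conditions: 3 M aq HCl, MeOH, 40 °C
Reagents that add atoms: none
Why: Acid-catalysed acetal exchange removes both aryl MOM ethers, and since the ring B prenyl group lies next to OMe and not next to a free phenol, no second chroman closure can follow under these mild conditions.

**Compound list**

| No. | Name | SMILES | Role |
|---|---|---|---|
| 1 | ethoxyacetylene | CCOC#C | starting material |
| 2 | prenyl bromide | CC(C)=CCBr | starting material |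
| 3 | lithium ethoxyacetylide | [Li]C#COCC | intermediate (not isolated) |
| 4 | 1-ethoxy-5-methylhex-4-en-1-yne | CCOC#CCC=C(C)C | intermediate |
| 5 | acetone | CC(C)=O | starting material |
| 6 | ketene | C=C=O | intermediate (not isolated) |
| 7 | 3-ethoxy-2-(3-methylbut-2-en-1-yl)cyclobut-2-en-1-one | CCOC1=C(CC=C(C)C)C(=O)C1 | intermediate |
| 8 | 3-hydroxy-2-(3-methylbut-2-en-1-yl)cyclobut-2-en-1-one | OC1=C(CC=C(C)C)C(=O)C1 | intermediate |
| 9 | 3,3-dimethyl-2-oxabicyclo[4.2.0]oct-1(6)-en-7-one | O=C1CC2=C1CCC(C)(C)O2 | intermediate |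
| 10 | 5-bromovanillin | COc1cc(C=O)cc(Br)c1O | starting material |
| 11 | 3-bromo-4,5-dihydroxybenzaldehyde | O=Cc1cc(O)c(O)c(Br)c1 | intermediate |
| 12 | 3-bromo-5-hydroxy-4-methoxybenzaldehyde | COc1c(O)cc(C=O)cc1Br | intermediate |
| 13 | 3-bromo-4-methoxy-5-(methoxymethoxy)benzaldehyde | COCOc1cc(C=O)cc(Br)c1OC | intermediate |
| 14 | methyl (E)-3-[3-bromo-4-methoxy-5-(methoxymethoxy)phenyl]prop-2-enoate | COC(=O)/C=C/c1cc(Br)c(OC)c(OCOC)c1 | intermediate |
| 15 | methyl (E)-3-[4-methoxy-3-(methoxymethoxy)-5-(3-methylbut-2-en-1-yl)phenyl]prop-2-enoate | COC(=O)/C=C/c1cc(OCOC)c(OC)c(CC=C(C)C)c1 | intermediate |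
| 16 | methyl 3-[4-methoxy-3-(methoxymethoxy)-5-(3-methylbut-2-en-1-yl)phenyl]propanoate | COC(=O)CCc1cc(OCOC)c(OC)c(CC=C(C)C)c1 | intermediate |
| 17 | 3-[4-methoxy-3-(methoxymethoxy)-5-(3-methylbut-2-en-1-yl)phenyl]propanal | O=CCCc1cc(OCOC)c(OC)c(CC=C(C)C)c1 | intermediate |
| 18 | ethynylmagnesium bromide | C#C[Mg]Br | starting material |
| 19 | racemic 5-[4-methoxy-3-(methoxymethoxy)-5-(3-methylbut-2-en-1-yl)phenyl]pent-1-yn-3-ol | C#CC(O)CCc1cc(OCOC)c(OC)c(CC=C(C)C)c1 | intermediate |
| 20 | racemic 3-(tert-butyldimethylsilyloxy)-5-Ar-pent-1-yne | C#CC(O[Si](C)(C)C(C)(C)C)CCc1cc(OCOC)c(OC)c(CC=C(C)C)c1 | intermediate |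
| 21 | lithium acetylide of 20 | [Li]C#CC(O[Si](C)(C)C(C)(C)C)CCc1cc(OCOC)c(OC)c(CC=C(C)C)c1 | intermediate (not isolated) |
| 22 | lithium ynolate from 21 | [Li]OC#CC(O[Si](C)(C)C(C)(C)C)CCc1cc(OCOC)c(OC)c(CC=C(C)C)c1 | intermediate (not isolated) |
| 23 | racemic 3-(tert-butyldimethylsilyloxy)-5-Ar-1-(triisopropylsilyloxy)pent-1-yne | CC(C)[Si](OC#CC(O[Si](C)(C)C(C)(C)C)CCc1cc(OCOC)c(OC)c(CC=C(C)C)c1)(C(C)C)C(C)C | intermediate |
| 24 | (6,6-dimethyl-2-methylideneoxan-3-ylidene)methanone (pyran vinylketene) | O=C=C1CCC(C)(C)OC1=C | intermediate (not isolated) |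
| 25 | 2-[1-(tert-butyldimethylsilyloxy)-3-Ar-propyl]-7,7-dimethyl-5-methylidene-3-(triisopropylsilyloxy)-6-oxaspiro[3.5]non-2-en-1-one (diastereomer mixture) | O=C1C(C(O[Si](C)(C)C(C)(C)C)CCc3cc(OCOC)c(OC)c(CC=C(C)C)c3)=C(O[Si](C(C)C)(C(C)C)C(C)C)C12CCC(C)(C)OC2=C | intermediate (not isolated) |
| 26 | dienylketene, ketene-bearing carbon cis to the C(=CH2)O carbon | O=C=C(C(O[Si](C)(C)C(C)(C)C)CCc2cc(OCOC)c(OC)c(CC=C(C)C)c2)/C(O[Si](C(C)C)(C(C)C)C(C)C)=C1/CCC(C)(C)OC1=C | intermediate (not isolated) |
| 27 | 6-[1-(tert-butyldimethylsilyloxy)-3-Ar-propyl]-2,2-dimethyl-5-(triisopropylsilyloxy)-3,4-dihydro-2H-chromen-7(8H)-one | O=C1CC2=C(CCC(C)(C)O2)C(O[Si](C(C)C)(C(C)C)C(C)C)=C1C(O[Si](C)(C)C(C)(C)C)CCc3cc(OCOC)c(OC)c(CC=C(C)C)c3 | intermediate (not isolated) |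
| 28 | racemic 6-[1-(tert-butyldimethylsilyloxy)-3-Ar-propyl]-2,2-dimethyl-5-(triisopropylsilyloxy)chroman-7-ol | COc1c(OCOC)cc(CCC(O[Si](C)(C)C(C)(C)C)c2c(O)cc3c(c2O[Si](C(C)C)(C(C)C)C(C)C)CCC(C)(C)O3)cc1CC=C(C)C | intermediate |
| 29 | racemic 7-O-MOM ether of 28 | COc1c(OCOC)cc(CCC(O[Si](C)(C)C(C)(C)C)c2c(OCOC)cc3c(c2O[Si](C(C)C)(C(C)C)C(C)C)CCC(C)(C)O3)cc1CC=C(C)C | intermediate |
| 30 | racemic 6-(1-hydroxy-3-Ar-propyl)-7-(methoxymethoxy)-2,2-dimethylchroman-5-ol | COc1c(OCOC)cc(CCC(O)c2c(OCOC)cc3c(c2O)CCC(C)(C)O3)cc1CC=C(C)C | intermediate |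
| 31 | 1-[5-hydroxy-7-(methoxymethoxy)-2,2-dimethylchroman-6-yl]-3-Ar-propan-1-one | COc1c(OCOC)cc(CCC(=O)c2c(OCOC)cc3c(c2O)CCC(C)(C)O3)cc1CC=C(C)C | intermediate |
| 32 | 1-(5,7-dihydroxy-2,2-dimethylchroman-6-yl)-3-[3-hydroxy-4-methoxy-5-(3-methylbut-2-en-1-yl)phenyl]propan-1-one | COc1c(O)cc(CCC(=O)c2c(O)cc3c(c2O)CCC(C)(C)O3)cc1CC=C(C)C | target |

**Step count**
- Total step count: 19.
- Longest linear sequence: 15 steps (steps 5 to 19). Steps 1 to 4 form the convergent branch.

**Steps most likely to fail**

1. **Step 15.**
 - *What may go wrong:* the vinylogous-ester resonance of the cyclobutenone may slow the first 4π opening. At the temperature then needed, other processes could take over: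
   - elimination across the tertiary C2–O1 bond of the pyran;
   - protonation of the siloxyalkyne;
   - thermal loss of silanol from the ortho-hydroxybenzylic silyl ether;
   - acylation of the new phenol by unreacted vinylketene.
 - *Fallback (known chemistry, sets out from 17, comes back at 32):* ring A is taken from phloroglucinol instead of being built. Phloroglucinol is condensed with 2-methylbut-3-en-2-ol (BF3·OEt2, dioxane) to 2,2-dimethylchroman-5,7-diol F1. Both phenols are capped (MOMCl, i-Pr2NEt) to give 5,7-bis(methoxymethoxy)-2,2-dimethylchroman F2. Directed ortho-lithiation between the two MOM ethers (n-BuLi, THF, 0 °C) gives the 6-lithiochroman F3. This adds to aldehyde 17 at −78 °C to give the fully capped carbinol F4. Dess–Martin oxidation gives the tris-MOM ketone F5, and HCl in MeOH removes the three MOM groups to reach 32.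

2. **Step 4.**
 - *What may go wrong:* three processes may outrun ring closure. These are reversible ionisation of the tertiary C–O bond, ring cleavage of the strained dione by adventitious water, and cationic oligomerisation of the prenyl group.
 - *Fallback (sets out from 7, comes back at 9):* the C–O bond is made at the ring carbon by addition–elimination instead of at the tertiary carbon by cation capture. Mukaiyama hydration of the prenyl alkene of 7 (Co(acac)2, PhSiH3, O2, THF) gives 3-ethoxy-2-(3-hydroxy-3-methylbutyl)cyclobut-2-en-1-one F6. Acid-catalysed intramolecular alkoxy exchange of the vinylogous ester (PPTS, benzene, 5 Å molecular sieves to take up ethanol) then closes the pyran ring to 9.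

3. **Step 17.**
 - *What may go wrong:* the benzylic C–O bond on the very electron-rich ring may ionise with help from phenoxide or acid (ortho-quinone methide formation, then dehydration or dimerisation) during desilylation or isolation. The hindered secondary silyl ether may also cleave only slowly under buffered conditions.
 - *Fallback (sets out from 29, comes back at 32):* deprotection is staged so that the carbinol is never free beside a free phenol and the oxidation runs on a fully capped ring A. One equivalent of Bu4NF at −20 °C removes only the aryl TIPS ether to give the C5 phenol still bearing the benzylic TBS ether F7. MOMCl and i-Pr2NEt give the 5,7-bis-MOM benzylic TBS ether F8. Bu4NF at 50 °C then frees the carbinol F4, Dess–Martin oxidation gives the ketone F5, and HCl in MeOH gives 32.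

**Further compounds**
F1 | step 15 | 2,2-dimethylchroman-5,7-diol | CC1(C)CCc2c(O)cc(O)cc2O1
F2 | step 15 | 5,7-bis(methoxymethoxy)-2,2-dimethylchroman | COCOc1cc(OCOC)c2c(c1)OC(C)(C)CC2
F3 | step 15 | 6-lithio-5,7-bis(methoxymethoxy)-2,2-dimethylchroman | [Li]c1c(OCOC)cc2OC(C)(C)CCc2c1OCOC
F4 | step 15 | racemic 1-[5,7-bis(methoxymethoxy)-2,2-dimethylchroman-6-yl]-3-Ar-propan-1-ol | COc1c(OCOC)cc(CCC(O)c2c(OCOC)cc3c(c2OCOC)CCC(C)(C)O3)cc1CC=C(C)C
F5 | step 15 | 1-[5,7-bis(methoxymethoxy)-2,2-dimethylchroman-6-yl]-3-Ar-propan-1-one | COc1c(OCOC)cc(CCC(=O)c2c(OCOC)cc3c(c2OCOC)CCC(C)(C)O3)cc1CC=C(C)C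
F6 | step 4 | 3-ethoxy-2-(3-hydroxy-3-methylbutyl)cyclobut-2-en-1-one | CCOC1=C(CCC(C)(C)O)C(=O)C1
F7 | step 17 | racemic 6-[1-(tert-butyldimethylsilyloxy)-3-Ar-propyl]-7-(methoxymethoxy)-2,2-dimethylchroman-5-ol | COc1c(OCOC)cc(CCC(O[Si](C)(C)C(C)(C)C)c2c(OCOC)cc3c(c2O)CCC(C)(C)O3)cc1CC=C(C)C
F8 | step 17 | racemic 6-[1-(tert-butyldimethylsilyloxy)-3-Ar-propyl]-5,7-bis(methoxymethoxy)-2,2-dimethylchroman | COc1c(OCOC)cc(CCC(O[Si](C)(C)C(C)(C)C)c2c(OCOC)cc3c(c2OCOC)CCC(C)(C)O3)cc1CC=C(C)C
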